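Readings and results were generated by integration for an exercise; the scatter is artificial.

Follow the reagent.

the same everywhere: substrate 0.25 M; free catalyst 2.5 mol% (in portions, 4)

| run | reagent | remark | time |
|---|---|---|---|
| west | 0.34 equiv | run made earlier; portions every 8.0 h |  |
| east | 0.75 equiv | run made earlier; portions every 8.0 h |  |
| flask | 0.500 equiv | the portions of free catalyst follow each other after 8.0 h, the first at the start | 5.0 d |

| run | time / d | product / % | substrate / % |
|---|---|---|---|
| west | 1.67 | 19 | 77 |
| west | 3.00 | 27 | 71 |
| west | 5.00 | 37 | 64 |
| west | 6.00 | 32 | 69 |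
| east | 0.500 | 5 | 92 |
| east | 1.04 | 18 | 77 |
| east | 2.50 | 52 | 45 |
| east | 6.00 | 77 | 26 |

(standard deviation of a reading: 2 percentage points)

- amount of product in percent of the substrate charged, at 12 h, 40 h, 3.0 d and 5.0 d

Each turnover consumes one reagent and one substrate, and both runs end near their reagent charge: west reads 32% on 0.34 equiv, east 77% on 0.75 equiv. Reagent is therefore the limiting reagent, and the unused part, charge minus product, is the quantity to track.

That unused part is taken to decay exponentially with a constant k, a pseudo-first-order fall. West gives 0.573 d⁻¹ and east 0.622 d⁻¹, readings with their scatter, so the mean k is 0.597 d⁻¹. The portions arrive on average after a delay t_d of 12.0 h. Both fold into one number, θ: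

θ = k·(t − t_d), reagent left = e^(−θ), product = reagent charge × (1 − e^(−θ))

θ counts the reagent time constants elapsed, with the catalyst treated as arriving whole at its mean delay. For the flask, this reagent time count at the end is 2.69.

My reckoning for the flask:

40 h: θ = 0.696, product 25.1%

3.0 d: θ = 1.49, product 38.8%

5.0 d: product 46.6%

Readings not used for k test this. At 6.00 d, the formula gives west 32.7% against 32% read, and east 72.2% against 77%, an east gap of 4.8 percentage points on a scatter of 2 points. Early on, one number fails: at 0.500 d θ is 0, yet east reads 5%. For 12 h, my reckoning for the flask therefore scales east's reading by charge, to 3.33%.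

The forecast gives 4%, 24%, 39% and 46%, holding that “the reagent is limiting and the flask should approach 50%”; at 40 h it stands 1.1 points below my reckoning.

The flask gives 4.44%, 24.8%, 39.1% and 47.1%.

    substrate + free catalyst → catalyst intermediate A (k = 9.10 L mol⁻¹ min⁻¹)
    reagent + catalyst intermediate A ⇌ catalyst intermediate B (K = 3.80 L mol⁻¹, k = 0.120 L mol⁻¹ min⁻¹)
    catalyst intermediate B → free catalyst + product (k = 0.0520 min⁻¹)

At 5.00 d, e^(−θ) leaves 6.80% of the reagent, and the flask holds 5.8% unbound. Catalyst intermediate B has a half-life of 0.22 h by its forward path alone, far shorter than the reagent time constant of 40.2 h. At 5.00 d, the flask's catalyst stands 98.9% as catalyst intermediate A, the resting state, and 1.04% as catalyst intermediate B. At twice the time, θ = 5.67 gives 49.8%, and the flask run that long gives 49.9%.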